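Target: kurarinol, (2S)-2-(2,4-dihydroxyphenyl)-7-hydroxy-8-[(2R)-5-hydroxy-5-methyl-2-(prop-1-en-2-yl)hexyl]-5-methoxychroman-4-one. Both descriptors were derived from the given SMILES.

**Retrosynthetic overview**
- Ring C is the only ring formed, and it is formed last. The (2S)-flavanone comes from a catalytic asymmetric 6-endo oxa-Michael closure of the free chalcone (kuraridinol). Rings A and B both come from resorcinol.
- The chalcone comes from an A-ring aryllithium (directed metalation) and a B-ring cinnamic Weinreb amide (bromination, then Heck).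
- The side-chain stereocentre is built by two boron-to-carbon 1,2-shifts. The first is a Pd-catalysed enantioselective conjunctive coupling of an alkyl-Bpin, vinylMgBr and the A-ring iodide. The second is a stereoretentive Zweifel isopropenylation.
- The A-ring iodide comes from resorcinol by MOM protection, ortho-lithiation/iodination, Ir C-H borylation/oxidation and O-methylation.
- The alkyl-Bpin comes from 2-methylbut-3-en-2-ol by silylation and hydroboration.

Assumption: the absolute sense of induction of the MandyPhos-Pd catalyst (step 7) is assigned by analogy. This catalyst exists in both enantiomeric series, so the antipode is used if the sense turns out reversed. The cinchona squaramide (step 13) exists in both pseudoenantiomeric series and is taken from the one that delivers the drawn configuration.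

**Route**

Step 1
Reactants: 1 resorcinol
Product: 2 1,3-bis(methoxymethoxy)benzene
Conditions: NaH (2.4 equiv), MOMCl (2.3 equiv), DMF, 0 °C to rt
Reagents that add atoms: chloromethyl methyl ether (MOMCl), COCCl
Why: Williamson-type O-alkylation of the bis-phenoxide gives the bis-MOM ether, which serves both aromatic rings and later directs the metalations.

Step 2
Reactants: 2 1,3-bis(methoxymethoxy)benzene
Product: 4 2-iodo-1,3-bis(methoxymethoxy)benzene, via 2-lithio arene 3 (not isolated)
Conditions: n-BuLi (1.1 equiv), THF, 0 °C, 1 h; I2 (1.15 equiv), -78 °C to rt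
Reagents that add atoms: n-butyllithium, [Li]CCCC (lithium in 3 only); iodine, II
Why: Directed ortho-metalation takes place only at C2 between the two cooperating OMOM groups, and iodinolysis fixes the future C8 position.

Step 3
Reactants: 4 2-iodo-1,3-bis(methoxymethoxy)benzene
Product: 6 4-iodo-3,5-bis(methoxymethoxy)phenol, via aryl pinacol boronate 5 (not isolated)
Conditions: [Ir(OMe)(cod)]2 (1.5 mol %), dtbpy (3 mol %), B2pin2 (0.6 equiv), THF, 70 °C; then 30 % H2O2, aq NaOH, 0 °C
Reagents that add atoms: bis(pinacolato)diboron, CC1(C)OB(OC1(C)C)B1OC(C)(C)C(C)(C)O1 (boron in 5 only); hydrogen peroxide, OO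
Why: Sterically controlled Ir-catalysed C-H borylation can reach only the C-H that has no ortho substituent (para to iodine, which is tolerated), and one-pot boronate oxidation installs the third ring oxygen.

Step 4
Reactants: 6 4-iodo-3,5-bis(methoxymethoxy)phenol
Product: 7 2-iodo-5-methoxy-1,3-bis(methoxymethoxy)benzene
Conditions: MeI, K2CO3, acetone, reflux
Reagents that add atoms: iodomethane, CI
Why: Williamson methylation of the only free phenol gives the future 5-OMe group.

Step 5
Reactants: 8 2-methylbut-3-en-2-ol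
Product: 9 triethyl[(2-methylbut-3-en-2-yl)oxy]silane
Conditions: TESOTf, 2,6-lutidine, CH2Cl2, 0 °C
Reagents that add atoms: triethylsilyl triflate, CC[Si](CC)(CC)OS(=O)(=O)C(F)(F)F
Why: Silyl triflate silylation works reliably on tertiary alcohols, and the TES ether survives organometallics yet falls off in the final acid deprotection at no extra step.

Step 6
Reactants: 9 triethyl[(2-methylbut-3-en-2-yl)oxy]silane
Product: 10 triethyl{[2-methyl-4-(4,4,5,5-tetramethyl-1,3,2-dioxaborolan-2-yl)butan-2-yl]oxy}silane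
Conditions: HBpin (1.2 equiv), [Ir(cod)Cl]2 (1.5 mol %), dppe (3 mol %), CH2Cl2, rt
Reagents that add atoms: pinacolborane, B1OC(C)(C)C(C)(C)O1
Why: Ir-catalysed anti-Markovnikov hydroboration of a terminal alkene next to a quaternary carbon gives only the primary boronate.

Step 7
Reactants: 10 triethyl{[2-methyl-4-(4,4,5,5-tetramethyl-1,3,2-dioxaborolan-2-yl)butan-2-yl]oxy}silane; 11 vinylmagnesium bromide; 7 2-iodo-5-methoxy-1,3-bis(methoxymethoxy)benzene
Product: 13 2-[(2R)-1-[4-methoxy-2,6-bis(methoxymethoxy)phenyl]-5-methyl-5-(triethylsilyloxy)hexan-2-yl]-4,4,5,5-tetramethyl-1,3,2-dioxaborolane, via vinyl boronate complex 12 (not isolated)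
Conditions: 10 (1.2 equiv) + 11 (1.18 equiv), THF, 0 °C to rt, NaOTf (2 equiv); then 7, Pd(OAc)2 (3 mol %), (Rp,Rp)-MandyPhos (3.6 mol %), THF, 60 °C, 16 h
Reagents that add atoms: none
Why: In this enantioselective conjunctive cross-coupling the cationic ArPd(diphosphine) species from 7 binds one face of the vinyl group of 12 and induces a 1,2-metallate shift of the primary alkyl group from boron to the alpha-carbon anti to Pd, and reductive elimination then forms the Ar-CH2 bond, so two C-C bonds and the (R)-centre are set under ligand control.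

Step 8
Reactants: 13 2-[(2R)-1-[4-methoxy-2,6-bis(methoxymethoxy)phenyl]-5-methyl-5-(triethylsilyloxy)hexan-2-yl]-4,4,5,5-tetramethyl-1,3,2-dioxaborolane; 14 2-bromopropene
Product: 18 2-[(2R)-5-methyl-2-(prop-1-en-2-yl)-5-(triethylsilyloxy)hexyl]-5-methoxy-1,3-bis(methoxymethoxy)benzene, via isopropenyllithium 15 (not isolated), via isopropenyl boronate complex 16 (not isolated), via beta-iodo boronate 17 (not isolated)
Conditions: 14, t-BuLi (2 equiv per 14), Et2O, -78 °C; 13, THF, -78 °C; I2 (1.2 equiv), THF, -78 °C; NaOMe, MeOH, -78 °C to rt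
Reagents that add atoms: tert-butyllithium, [Li]C(C)(C)C (lithium in 15 and 16 only); iodine, II (iodine in 17 only)
Why: In the Zweifel olefination, iodonium formation on the isopropenyl group of 16 triggers a stereoretentive 1,2-metallate shift of the secondary alkyl group, and methoxide-induced anti-elimination of boron and iodine from 17 gives the isopropenyl group with the (R)-centre unchanged.

Step 9
Reactants: 2 1,3-bis(methoxymethoxy)benzene
Product: 19 1-bromo-2,4-bis(methoxymethoxy)benzene
Conditions: NBS (1.0 equiv), MeCN, 0 °C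
Reagents that add atoms: N-bromosuccinimide, O=C1CCC(=O)N1Br
Why: Electrophilic aromatic bromination goes to C4, which is para to one OMOM and ortho to the other, while C2 is hindered.

Step 10
Reactants: 19 1-bromo-2,4-bis(methoxymethoxy)benzene; 20 N-methoxy-N-methylacrylamide
Product: 21 (E)-3-[2,4-bis(methoxymethoxy)phenyl]-N-methoxy-N-methylprop-2-enamide
Conditions: Pd(OAc)2 (2 mol %), P(o-tol)3 (6 mol %), Et3N, DMF, 100 °C
Reagents that add atoms: none
Why: The Mizoroki-Heck reaction with an acrylamide gives the (E)-cinnamamide through syn-insertion and syn-beta-hydride elimination.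

Step 11
Reactants: 18 2-[(2R)-5-methyl-2-(prop-1-en-2-yl)-5-(triethylsilyloxy)hexyl]-5-methoxy-1,3-bis(methoxymethoxy)benzene; 21 (E)-3-[2,4-bis(methoxymethoxy)phenyl]-N-methoxy-N-methylprop-2-enamide
Product: 24 (E)-3-[2,4-bis(methoxymethoxy)phenyl]-1-{6-methoxy-2,4-bis(methoxymethoxy)-3-[(2R)-5-methyl-2-(prop-1-en-2-yl)-5-(triethylsilyloxy)hexyl]phenyl}prop-2-en-1-one, via aryllithium 22 (not isolated), via tetrahedral lithium adduct 23 (not isolated)
Conditions: n-BuLi (1.1 equiv), THF, 0 °C, 1 h; 21 (1.1 equiv), -78 to -20 °C; sat. aq NH4Cl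
Reagents that add atoms: n-butyllithium, [Li]CCCC (lithium in 22 and 23 only)
Why: Directed ortho-metalation can occur only at the two constitutionally equivalent C-H positions flanked by OMOM and OMe, and Weinreb ketone synthesis through the chelated adduct 23 stops cleanly at the enone.

Step 12
Reactants: 24 (E)-3-[2,4-bis(methoxymethoxy)phenyl]-1-{6-methoxy-2,4-bis(methoxymethoxy)-3-[(2R)-5-methyl-2-(prop-1-en-2-yl)-5-(triethylsilyloxy)hexyl]phenyl}prop-2-en-1-one
Product: 25 kuraridinol, that is (E)-1-{2,4-dihydroxy-3-[(2R)-5-hydroxy-5-methyl-2-(prop-1-en-2-yl)hexyl]-6-methoxyphenyl}-3-(2,4-dihydroxyphenyl)prop-2-en-1-one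
Conditions: HCl (1 M in MeOH), 25 °C, dark, 3 h
Reagents that add atoms: none
Why: Acid-catalysed acetal exchange and silyl ether solvolysis remove four MOM groups and the TES group in one operation under conditions mild enough to leave the isopropenyl group, the tertiary alcohol and the (E)-enone untouched.

Step 13
Reactants: 25 kuraridinol
Product: 26 kurarinol, (2S)-2-(2,4-dihydroxyphenyl)-7-hydroxy-8-[(2R)-5-hydroxy-5-methyl-2-(prop-1-en-2-yl)hexyl]-5-methoxy-2,3-dihydrochromen-4-one
Conditions: 9-amino-9-deoxy-epi-dihydroquinine or 9-amino-9-deoxy-epi-dihydroquinidine 3,5-bis(trifluoromethyl)phenyl squaramide (10 mol %; the pseudoenantiomer that gives the (2S)-flavanone), t-BuOMe/CH2Cl2 1:1, -10 °C, dark, Ar, 72 h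
Reagents that add atoms: none
Why: Proposed new method: a catalytic enantioselective 6-endo-trig oxa-Michael closure of a non-activated, fully unprotected 2'-hydroxychalcone, in which the quinuclidine nitrogen is the general base for the 2'-OH, the squaramide N-H pair takes the enone C=O over from the intramolecular hydrogen bond and lowers its LUMO, and the B-ring 2-OH next to C-beta gives a third hydrogen bond to a squaramide carbonyl so that the s-cis enone is held rigidly and the phenoxide reaches only the Si face of C-beta (giving 2S) before the quinuclidinium protonates the enolate at C3; the 6'-OMe/3'-alkyl buttressing twists the aroyl group out of conjugation, so closure is exergonic and retro-Michael racemisation is frozen at -10 °C with so weak a base, and the remote (R)-centre exerts no bias; the closest known reaction types are the cinchona-thiourea oxa-Michael cyclisation of alpha-carboxy-activated 2'-hydroxychalcones and the enzymatic chalcone isomerase reaction.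

**Compound list**

1 | resorcinol | Oc1cccc(O)c1 | starting material
2 | 1,3-bis(methoxymethoxy)benzene | COCOc1cccc(OCOC)c1 | intermediate
3 | 2-lithio-1,3-bis(methoxymethoxy)benzene | [Li]c1c(OCOC)cccc1OCOC | intermediate
4 | 2-iodo-1,3-bis(methoxymethoxy)benzene | COCOc1cccc(OCOC)c1I | intermediate
5 | 2-[4-iodo-3,5-bis(methoxymethoxy)phenyl]-4,4,5,5-tetramethyl-1,3,2-dioxaborolane | COCOc1cc(B2OC(C)(C)C(C)(C)O2)cc(OCOC)c1I | intermediate
6 | 4-iodo-3,5-bis(methoxymethoxy)phenol | COCOc1cc(O)cc(OCOC)c1I | intermediate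
7 | 2-iodo-5-methoxy-1,3-bis(methoxymethoxy)benzene | COCOc1cc(OC)cc(OCOC)c1I | intermediate
8 | 2-methylbut-3-en-2-ol | C=CC(C)(C)O | starting material
9 | triethyl[(2-methylbut-3-en-2-yl)oxy]silane | C=CC(C)(C)O[Si](CC)(CC)CC | intermediate
10 | triethyl{[2-methyl-4-(4,4,5,5-tetramethyl-1,3,2-dioxaborolan-2-yl)butan-2-yl]oxy}silane | CC[Si](CC)(CC)OC(C)(C)CCB1OC(C)(C)C(C)(C)O1 | intermediate
11 | vinylmagnesium bromide | C=C[Mg]Br | starting material
12 | bromomagnesium 2-ethenyl-4,4,5,5-tetramethyl-2-[3-methyl-3-(triethylsilyloxy)butyl]-1,3,2-dioxaborolan-2-uide (vinyl boronate complex) | C=C[B-]1(CCC(C)(C)O[Si](CC)(CC)CC)OC(C)(C)C(C)(C)O1.[Mg+]Br | intermediate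
13 | 2-[(2R)-1-[4-methoxy-2,6-bis(methoxymethoxy)phenyl]-5-methyl-5-(triethylsilyloxy)hexan-2-yl]-4,4,5,5-tetramethyl-1,3,2-dioxaborolane | CC1(C)OB(OC1(C)C)[C@H](CCC(C)(C)O[Si](CC)(CC)CC)Cc1c(OCOC)cc(OC)cc1OCOC | intermediate
14 | 2-bromopropene | C=C(C)Br | starting material
15 | isopropenyllithium | [Li]C(C)=C | intermediate
16 | lithium B-(prop-1-en-2-yl) boronate complex of 13, (R) at the carbon on boron | C=C(C)[B-]1(OC(C)(C)C(C)(C)O1)[C@H](CCC(C)(C)O[Si](CC)(CC)CC)Cc1c(OCOC)cc(OC)cc1OCOC.[Li+] | intermediate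
17 | 2-[(3R)-1-iodo-3-{[4-methoxy-2,6-bis(methoxymethoxy)phenyl]methyl}-2,6-dimethyl-6-(triethylsilyloxy)heptan-2-yl]-4,4,5,5-tetramethyl-1,3,2-dioxaborolane (both C2 epimers) | ICC(C)(B1OC(C)(C)C(C)(C)O1)[C@H](CCC(C)(C)O[Si](CC)(CC)CC)Cc1c(OCOC)cc(OC)cc1OCOC | intermediate
18 | 2-[(2R)-5-methyl-2-(prop-1-en-2-yl)-5-(triethylsilyloxy)hexyl]-5-methoxy-1,3-bis(methoxymethoxy)benzene | C=C(C)[C@H](CCC(C)(C)O[Si](CC)(CC)CC)Cc1c(OCOC)cc(OC)cc1OCOC | intermediate
19 | 1-bromo-2,4-bis(methoxymethoxy)benzene | COCOc1ccc(Br)c(OCOC)c1 | intermediate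
20 | N-methoxy-N-methylacrylamide | C=CC(=O)N(C)OC | starting material
21 | (E)-3-[2,4-bis(methoxymethoxy)phenyl]-N-methoxy-N-methylprop-2-enamide | COCOc1ccc(/C=C/C(=O)N(C)OC)c(OCOC)c1 | intermediate
22 | aryllithium from 18, lithium between OMe and OMOM | C=C(C)[C@H](CCC(C)(C)O[Si](CC)(CC)CC)Cc1c(OCOC)cc(OC)c([Li])c1OCOC | intermediate
23 | lithium alkoxide of the tetrahedral adduct of 22 to 21 (carbinol carbon unassigned) | C=C(C)[C@H](CCC(C)(C)O[Si](CC)(CC)CC)Cc1c(OCOC)cc(OC)c(C(O[Li])(/C=C/c2ccc(OCOC)cc2OCOC)N(C)OC)c1OCOC | intermediate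
24 | (E)-3-[2,4-bis(methoxymethoxy)phenyl]-1-{6-methoxy-2,4-bis(methoxymethoxy)-3-[(2R)-5-methyl-2-(prop-1-en-2-yl)-5-(triethylsilyloxy)hexyl]phenyl}prop-2-en-1-one | C=C(C)[C@H](CCC(C)(C)O[Si](CC)(CC)CC)Cc1c(OCOC)cc(OC)c(C(=O)/C=C/c2ccc(OCOC)cc2OCOC)c1OCOC | intermediate
25 | kuraridinol, (E)-1-{2,4-dihydroxy-3-[(2R)-5-hydroxy-5-methyl-2-(prop-1-en-2-yl)hexyl]-6-methoxyphenyl}-3-(2,4-dihydroxyphenyl)prop-2-en-1-one | C=C(C)[C@H](CCC(C)(C)O)Cc1c(O)cc(OC)c(C(=O)/C=C/c2ccc(O)cc2O)c1O | intermediate
26 | kurarinol, (2S)-2-(2,4-dihydroxyphenyl)-7-hydroxy-8-[(2R)-5-hydroxy-5-methyl-2-(prop-1-en-2-yl)hexyl]-5-methoxy-2,3-dihydrochromen-4-one | C=C(C)[C@H](CCC(C)(C)O)Cc1c(O)cc(OC)c2c1O[C@H](c1ccc(O)cc1O)CC2=O | target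

**Totals**

Total step count: 13.
Longest linear sequence: 9 steps (1, 2, 3, 4, 7, 8, 11, 12, 13).

**Three steps most likely to fail**

**Step 13 (the proposed new method).**
- Risk: the acidic 4'-OH buffers the amine, so turnover may be slow.
- Risk: an uncatalysed racemic closure may compete.
- Risk: the three-point binding model may not translate into high selectivity.
- Fallback (known chemistry), from 25 back to 26: NaOAc in refluxing EtOH (or 1 % aq NaOH at 0 °C) closes the ring without facial control. This gives 26 together with its C2 epimer (2R)-epi-kurarinol F5. The fixed (R)-side-chain centre makes the two compounds diastereomers, and they are separated by preparative HPLC on an amylose-type phase. F5 is re-equilibrated through 25 with the same base and recycled.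

**Step 7.**
- Risk: the iodide 7 is electron-rich and carries two ortho-alkoxy groups. Alkene binding to the crowded aryl-Pd cation may therefore lose to direct vinyl transfer or to reduction.
- Fallback, from 7 back to 13: this replaces catalyst control by a stoichiometric chiral carbenoid.
  - I/Mg exchange on 7 (i-PrMgCl·LiCl, THF, -20 °C), addition to 2-(chloromethyl)-4,4,5,5-tetramethyl-1,3,2-dioxaborolane and warming give the benzylic pinacol boronate F1 by a Matteson-type shift.
  - Commercial 4-methylpentane-1,4-diol is carbamoylated at the primary hydroxyl (i-Pr2NCOCl, Et3N) to the hydroxy carbamate F2. Silylation (TESOTf, 2,6-lutidine) then gives the TES carbamate F3.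
  - Deprotonation of F3 with s-BuLi/(-)-sparteine (Et2O, -78 °C), addition of F1 and warming with MgBr2 give 13. This is a stereospecific lithiation-borylation: retention on borylation and inversion in the 1,2-shift convert the (S)-carbenoid into the (R)-boronate.

**Step 12.**
- Risk: Brønsted acid may trigger premature, non-selective flavanone closure.
- Risk: the B-ring 2-OH may cyclise to a flavylium salt after E/Z isomerisation.
- Risk: the 4'-OH may close a chroman ring onto the isopropenyl group.
- Fallback, from 24 back to 25: this avoids protic acid by trans-protection. TMSOTf with 2,2'-bipyridyl (MeCN, 0 °C to rt) exchanges each aryl MOM ether for a silyl ether, giving the tetrakis(trimethylsilyl) ether F4. Et3N·3HF (THF, 0 °C) then removes the four TMS groups and the TES group.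

**Further compounds**

F1 | step 7 | 2-{[4-methoxy-2,6-bis(methoxymethoxy)phenyl]methyl}-4,4,5,5-tetramethyl-1,3,2-dioxaborolane | COCOc1cc(OC)cc(OCOC)c1CB1OC(C)(C)C(C)(C)O1
F2 | step 7 | 4-hydroxy-4-methylpentyl N,N-diisopropylcarbamate | CC(C)N(C(C)C)C(=O)OCCCC(C)(C)O
F3 | step 7 | 4-methyl-4-(triethylsilyloxy)pentyl N,N-diisopropylcarbamate | CC(C)N(C(C)C)C(=O)OCCCC(C)(C)O[Si](CC)(CC)CC
F4 | step 12 | (E)-3-[2,4-bis(trimethylsilyloxy)phenyl]-1-{6-methoxy-3-[(2R)-5-methyl-2-(prop-1-en-2-yl)-5-(triethylsilyloxy)hexyl]-2,4-bis(trimethylsilyloxy)phenyl}prop-2-en-1-one | C=C(C)[C@H](CCC(C)(C)O[Si](CC)(CC)CC)Cc1c(O[Si](C)(C)C)cc(OC)c(C(=O)/C=C/c2ccc(O[Si](C)(C)C)cc2O[Si](C)(C)C)c1O[Si](C)(C)C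
F5 | step 13 | (2R)-2-(2,4-dihydroxyphenyl)-7-hydroxy-8-[(2R)-5-hydroxy-5-methyl-2-(prop-1-en-2-yl)hexyl]-5-methoxy-2,3-dihydrochromen-4-one | C=C(C)[C@H](CCC(C)(C)O)Cc1c(O)cc(OC)c2c1O[C@@H](c1ccc(O)cc1O)CC2=O
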